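**Plan**
1. Retrosynthesis cuts first the two ArCH2–C6 bonds that join the terminal dienone rings to the aromatic core (both at once, since the core is C2v-symmetric). It then cuts, in each terminal ring, the C3–C4 bond between the enolic carbonyl carbon next to the butanoyl-bearing C2 and the quaternary CMe2 carbon. Last it cuts the central ArCH2–Ar bridge.
2. The feature used: ring atoms C3, C2, C1, C6, C5, C4 of a 2-butanoyl-4,4-dimethylcyclohexane-1,3,5-trione are, in the same order, C2, C3, C4, C5, C6 and the isopropyl methine of 3-butanoyl-4-hydroxy-6-isopropyl-2-pyrone. The two are isomers that differ only in O1–C2 versus C3–C4 bonding, so the gem-dimethyl carbon is a tertiary enolate carbon waiting next to a masked acyl group.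
3. Forward, fragment A: dioxinone, then keto-dioxinone, then the pyrone ring (closed through oxygen), then C3-butanoylation, then a base-triggered ring opening to a dienediolate ketene that recloses through carbon to the carbocycle. The ring is thereby built with all substituents in place and no C-methylation of a phenol.
4. Forward, fragment B and union: phloroglucinol, then the butyrophenone, then the methylene-bridged bis-arene, then its bis-Mannich base; the last step attaches two molecules of the dienone to both ends of this core in one operation (two-directional).
5. Stereochemistry: the target has no stereogenic centre and no stereogenic double bond, so nothing has to be set.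

Key step: step 4

Remark: the terminal rings are enolised 2-acylcyclohexane-1,3,5-triones; their enol tautomers interconvert freely and are treated as one compound, drawn as in the target structure.

**Route**

Step 1
Reactants: 1 2,2,6-trimethyl-4H-1,3-dioxin-4-one (2.0 equiv); 2 2-methylpropanoyl chloride (1.0 equiv)
Product: 4 2,2-dimethyl-6-(3-methyl-2-oxobutyl)-4H-1,3-dioxin-4-one, via lithium dienolate 3 (not isolated)
Conditions: LiN(SiMe3)2 (2.0 equiv), THF, −78 °C; then 2, −78 to −40 °C; aq. NH4Cl
Reagents that add atoms: none
Why: Vinylogous deprotonation of the C6 methyl group gives the lithium dienolate, which is C-acylated at its terminal carbon by the acid chloride (vinylogous Claisen-type acylation, the standard route to keto-dioxinones); the second equivalent of dienolate takes up the more acidic proton of the product.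

Step 2
Reactants: 4 2,2-dimethyl-6-(3-methyl-2-oxobutyl)-4H-1,3-dioxin-4-one
Product: 6 4-hydroxy-6-(propan-2-yl)-2H-pyran-2-one, via acylketene 5 (not isolated)
Conditions: toluene, 110 °C
Reagents that add atoms: none
Why: Thermal retro-hetero-Diels–Alder loss of acetone releases an acylketene that is captured by the enol oxygen of the neighbouring 1,3-diketone (6π oxa-electrocyclisation, in effect a lactonisation), the established thermolysis of keto-dioxinones to 6-substituted 4-hydroxy-2-pyrones.

Step 3
Reactants: 6 4-hydroxy-6-(propan-2-yl)-2H-pyran-2-one; 7 butanoic acid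
Product: 9 3-butanoyl-4-hydroxy-6-(propan-2-yl)-2H-pyran-2-one, via pyranyl butanoate 8 (not isolated)
Conditions: N,N'-dicyclohexylcarbodiimide (1.2 equiv), 4-(dimethylamino)pyridine (0.3 equiv), toluene, 20 °C then 90 °C
Reagents that add atoms: none
Why: Steglich esterification of the acidic 4-hydroxyl group and 4-(dimethylamino)pyridine-mediated O-to-C acyl migration (a Fries-type 1,3-shift through the acylpyridinium pyronate ion pair) place the butanoyl group on C3, the only nucleophilic ring carbon, as in known one-pot 3-acylations of 4-hydroxy-6-alkyl-2-pyrones.

Step 4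
Reactants: 9 3-butanoyl-4-hydroxy-6-(propan-2-yl)-2H-pyran-2-one
Product: 11 2-butanoyl-3,5-dihydroxy-4,4-dimethylcyclohexa-2,5-dien-1-one, via ketene dienediolate 10 (not isolated)
Conditions: KN(SiMe3)2 (3.2 equiv), THF, −78 to 60 °C; then 1 M HCl
Reagents that add atoms: none
Why: Proposed new method: the first equivalent of amide gives the 4-pyronate and a further one removes the isopropyl methine proton (vinylogous to C4=O through C5=C6), so that the lactone becomes an ester enolate with an enolate leaving group and fragments by E1cB to the butanoyl ketene 10, in which the former C4=C5 bond holds the ketene and the new Me2C=C(O−) terminus cis; a thermally allowed disrotatory 6π-electrocyclisation (equally described as a 6-endo-dig, enolendo C-acylation of the tertiary enolate carbon by the ketene) should then join the former lactone carbonyl carbon to the methine carbon, and acid work-up should give 11. The closest known reaction types are the base-induced rearrangement of enol lactones to cyclic 1,3-diones (ylidenebutenolide to cyclopentenedione, Baker–Venkataraman O-to-C acyl transfer), the Claisen recyclisation of 2-pyrones to phloroglucinols, and the 6π closure of dienylketenes that ends the Danheiser benzannulation and the Moore cyclisation, which stops at the cyclohexadienone when the terminus is disubstituted. One six-membered carbocycle is closed in the 6π mode; no stereocentre is created, and the single geometric requirement, a cis central double bond in the triene, is inherited from the pyrone ring. The step needs C- over O-acylation, methine over side-chain deprotonation and retention of the butanoyl group: O-attack only regenerates the pyrone dianion, the butanoyl enolate has no exit (it would have to bridge C3 and C6 of the intact ring, and after ring opening C6 is an enolate carbon, so no aldol aromatisation is open), and reversible proton transfer through HN(SiMe3)2 should funnel the material through the methine anion. The non-nucleophilic amide base avoids the retro-Claisen deacylation that alkoxides cause in 3-acyl-4-hydroxy-2-pyrones, and the product leaves as a doubly vinylogous carboxylate, which should make the closure irreversible.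

Step 5
Reactants: 12 benzene-1,3,5-triol (phloroglucinol); 13 butanoyl chloride
Product: 14 1-(2,4,6-trihydroxyphenyl)butan-1-one
Conditions: AlCl3 (3.5 equiv), nitrobenzene/CH2Cl2, 0 to 40 °C; ice, 2 M HCl
Reagents that add atoms: none
Why: Friedel–Crafts C-acylation of the very electron-rich triol stops after one acyl group because the chelated aryl ketone deactivates the ring.

Step 6
Reactants: 14 1-(2,4,6-trihydroxyphenyl)butan-1-one (2.0 equiv)
Product: 16 bis(3-butanoyl-2,4,6-trihydroxyphenyl)methane, via hydroxymethyl phenol 15 (not isolated)
Conditions: 37% aq. CH2O (0.5 equiv per 14), 2% aq. KOH, 0 to 20 °C; then 1 M HCl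
Reagents that add atoms: formaldehyde, C=O
Why: Lederer–Manasse hydroxymethylation of the phenoxide and condensation of the benzylic alcohol with a second phenoxide (phenol–formaldehyde condensation) give the diarylmethane, and the two-to-one stoichiometry together with the low solubility of 16 should hold the reaction at the dimer.

Step 7
Reactants: 16 bis(3-butanoyl-2,4,6-trihydroxyphenyl)methane
Product: 18 bis[3-butanoyl-5-(dimethylaminomethyl)-2,4,6-trihydroxyphenyl]methane, via mono-Mannich base 17 (not isolated)
Conditions: CH2(NMe2)2 (2.2 equiv), 1,4-dioxane, 20 °C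
Reagents that add atoms: bis(dimethylamino)methane, CN(C)CN(C)C
Why: Mannich aminomethylation with a preformed aminal takes place at the single unsubstituted carbon of each phloroglucinol ring, so both ends of the symmetric core are functionalised alike and no regiochemical choice arises.

Step 8
Reactants: 18 bis[3-butanoyl-5-(dimethylaminomethyl)-2,4,6-trihydroxyphenyl]methane; 11 2-butanoyl-3,5-dihydroxy-4,4-dimethylcyclohexa-2,5-dien-1-one (2.2 equiv)
Product: 20 bis{3-butanoyl-5-[(5-butanoyl-2,4-dihydroxy-3,3-dimethyl-6-oxocyclohexa-1,4-dien-1-yl)methyl]-2,4,6-trihydroxyphenyl}methane (the target CNP0110234.0), via mono-adduct 19 (not isolated)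
Conditions: 1,4-dioxane, 85 °C, slow N2 stream; then 1 M HCl work-up
Reagents that add atoms: none
Why: Two-directional alkylation by elimination–addition: the vinylogous acid 11 protonates each benzylic amine, loss of dimethylamine unmasks the ortho-hydroxybenzyl electrophile, and C6 of 11, its only free nucleophilic carbon, adds in a Michael sense (the known reactivity of phenolic Mannich bases toward cyclic 1,3-dicarbonyl compounds); neither partner can pair with itself because 18 has no free ring carbon and 11 has no electrophilic carbon.

**Compound list**
1 | 2,2,6-trimethyl-4H-1,3-dioxin-4-one | CC1=CC(=O)OC(C)(C)O1 | starting material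
2 | 2-methylpropanoyl chloride | CC(C)C(=O)Cl | starting material
3 | lithium dienolate of 1, lithium 2,2-dimethyl-6-methylidene-6H-1,3-dioxin-4-olate (not isolated) | C=C1C=C(O[Li])OC(C)(C)O1 | intermediate
4 | 2,2-dimethyl-6-(3-methyl-2-oxobutyl)-4H-1,3-dioxin-4-one | CC(C)C(=O)CC1=CC(=O)OC(C)(C)O1 | intermediate
5 | acylketene 6-methyl-3,5-dioxohept-1-en-1-one (not isolated) | CC(C)C(=O)CC(=O)C=C=O | intermediate
6 | 4-hydroxy-6-(propan-2-yl)-2H-pyran-2-one | CC(C)C1=CC(O)=CC(=O)O1 | intermediate
7 | butanoic acid | CCCC(=O)O | starting material
8 | 2-oxo-6-(propan-2-yl)-2H-pyran-4-yl butanoate (not isolated) | CCCC(=O)OC1=CC(=O)OC(C(C)C)=C1 | intermediate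
9 | 3-butanoyl-4-hydroxy-6-(propan-2-yl)-2H-pyran-2-one | CCCC(=O)C1=C(O)C=C(C(C)C)OC1=O | intermediate
10 | dipotassium 2-butanoyl-6-methyl-1-oxohepta-1,3,5-triene-3,5-diolate, ketene carbon chain and Me2C=C(O−) unit cis on the C3=C4 bond (not isolated) | CCCC(=O)C(=C=O)/C([O-])=C\C([O-])=C(C)C.[K+].[K+] | intermediate
11 | 2-butanoyl-3,5-dihydroxy-4,4-dimethylcyclohexa-2,5-dien-1-one (butyrylfilicinic acid) | CCCC(=O)C1=C(O)C(C)(C)C(O)=CC1=O | intermediate
12 | benzene-1,3,5-triol (phloroglucinol) | Oc1cc(O)cc(O)c1 | starting material
13 | butanoyl chloride | CCCC(=O)Cl | starting material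
14 | 1-(2,4,6-trihydroxyphenyl)butan-1-one | CCCC(=O)c1c(O)cc(O)cc1O | intermediate
15 | 1-[2,4,6-trihydroxy-3-(hydroxymethyl)phenyl]butan-1-one (not isolated) | CCCC(=O)c1c(O)cc(O)c(CO)c1O | intermediate
16 | bis(3-butanoyl-2,4,6-trihydroxyphenyl)methane | CCCC(=O)c1c(O)cc(O)c(Cc2c(O)cc(O)c(C(=O)CCC)c2O)c1O | intermediate
17 | [3-butanoyl-5-(dimethylaminomethyl)-2,4,6-trihydroxyphenyl](3-butanoyl-2,4,6-trihydroxyphenyl)methane (not isolated) | CCCC(=O)c1c(O)c(CN(C)C)c(O)c(Cc2c(O)cc(O)c(C(=O)CCC)c2O)c1O | intermediate
18 | bis[3-butanoyl-5-(dimethylaminomethyl)-2,4,6-trihydroxyphenyl]methane | CCCC(=O)c1c(O)c(CN(C)C)c(O)c(Cc2c(O)c(CN(C)C)c(O)c(C(=O)CCC)c2O)c1O | intermediate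
19 | {3-butanoyl-5-[(5-butanoyl-2,4-dihydroxy-3,3-dimethyl-6-oxocyclohexa-1,4-dien-1-yl)methyl]-2,4,6-trihydroxyphenyl}[3-butanoyl-5-(dimethylaminomethyl)-2,4,6-trihydroxyphenyl]methane (not isolated) | CCCC(=O)C1=C(O)C(C)(C)C(O)=C(Cc2c(O)c(Cc3c(O)c(CN(C)C)c(O)c(C(=O)CCC)c3O)c(O)c(C(=O)CCC)c2O)C1=O | intermediate
20 | bis{3-butanoyl-5-[(5-butanoyl-2,4-dihydroxy-3,3-dimethyl-6-oxocyclohexa-1,4-dien-1-yl)methyl]-2,4,6-trihydroxyphenyl}methane (CNP0110234.0) | CCCC(=O)C1=C(O)C(C)(C)C(O)=C(Cc2c(O)c(Cc3c(O)c(CC4=C(O)C(C)(C)C(O)=C(C(=O)CCC)C4=O)c(O)c(C(=O)CCC)c3O)c(O)c(C(=O)CCC)c2O)C1=O | target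

**Step count and risks**
Total steps: 8. Longest linear sequence: 5 (steps 1, 2, 3, 4, 8); the second branch (steps 5, 6, 7) joins in step 8.

Steps most likely to fail:

1. Step 4 (proposed new method). The methine proton may not be removed from the already anionic pyronate, or the dianion may not fragment below the temperature at which it decomposes, so that the pyrone is simply recovered; intermolecular capture of the ketene would lead to oligomerisation. The fallback uses known chemistry, sets out from 14 and returns at 11. It is the classical dearomative gem-dimethylation of an acylphloroglucinol (NaOMe, MeI, MeOH, 0 to 20 °C), with under- and over-methylated material removed by chromatography. It makes no compound outside the list (F0), and steps 1 to 3 then fall away.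

2. Step 8. The elimination–addition is reversible, so retro-Michael cleavage may redistribute methylene bridges, at the new links or at the central diarylmethane, and re-addition of the released dimethylamine may stall the reaction at the mono-adduct. The fallback sets out from 16 and returns at 20, and replaces the reversible amine exchange by an irreversible hydride capture. Vilsmeier–Haack formylation (POCl3, DMF, EtOAc, 0 to 20 °C; aq. NaOAc) of the one free carbon of each ring should give bis(3-butanoyl-5-formyl-2,4,6-trihydroxyphenyl)methane F1. Knoevenagel condensation of F1 with two equivalents of 11, in the presence of Hantzsch ester (diethyl 2,6-dimethyl-1,4-dihydropyridine-3,5-dicarboxylate) and catalytic L-proline (CH2Cl2/EtOH, 20 °C), should form the double Knoevenagel adduct F2, whose exocyclic alkene geometry is undefined and of no consequence. F2 is reduced by conjugate hydride transfer as it forms, which should give 20.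

3. Step 7. The second aminomethylation may stay incomplete, or the Mannich base may lose amine prematurely and condense with unreacted 16, which would start chain growth. The fallback sets out from 11 and 16 and returns at 20, with the polarity of the union reversed. Aminomethylation of 11 at C6 with CH2(NMe2)2 (1,4-dioxane, 20 °C) should give 2-butanoyl-6-[(dimethylamino)methyl]-3,5-dihydroxy-4,4-dimethylcyclohexa-2,5-dien-1-one F3, a zwitterion. Heating two equivalents of F3 with 16 (1,4-dioxane, 80 °C) should release the 6-methylene trione, which alkylates the free carbon of each aromatic ring in a Friedel–Crafts-type Michael addition and gives 20.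

**Further compounds**
F0 | step 4 | none | none
F1 | step 8 | bis(3-butanoyl-5-formyl-2,4,6-trihydroxyphenyl)methane | CCCC(=O)c1c(O)c(C=O)c(O)c(Cc2c(O)c(C=O)c(O)c(C(=O)CCC)c2O)c1O
F2 | step 8 | double Knoevenagel adduct of F1 with two molecules of 11 (exocyclic alkene geometry undefined) | CCCC(=O)C1=C(O)C(C)(C)C(=O)C(=Cc2c(O)c(Cc3c(O)c(C=C4C(=O)C(C)(C)C(O)=C(C(=O)CCC)C4=O)c(O)c(C(=O)CCC)c3O)c(O)c(C(=O)CCC)c2O)C1=O
F3 | step 7 | 2-butanoyl-6-[(dimethylamino)methyl]-3,5-dihydroxy-4,4-dimethylcyclohexa-2,5-dien-1-one | CCCC(=O)C1=C(O)C(C)(C)C(O)=C(CN(C)C)C1=O
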